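**Plan**

- With the oxepene numbered O1, C2 (quaternary, S), C3, C4, C5=C6, C7, C7 is a single CH2 held between O1 and the ring alkene. It can therefore be the acetal carbon of a methoxymethyl ether on the C2 oxygen, joined to C6 of a vinylsilane.
- Cuts, in retrosynthetic order: C6–C7 (ring), O1–C7 (acetal), C2–CH2C(O)Ar (aldol), C2–C3 (Grignard acylation), C6–side chain (sp2–sp3 coupling).
- Forward: a side-chain zinc reagent is coupled to an α-iodovinylsilane, the chain is extended to an allyl α-keto ester, the aryl ketone arm is added by aldol reaction and the tertiary alcohol is etherified. The only ring, the oxepene, closes last; fluoride and palladium deprotections finish.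
- Stereochemistry: C2 comes from a Cu(OTf)2–bis(oxazoline) Mukaiyama aldol. The ring alkene comes from the Z-vinylsilane (cis-hydroalumination/iodination, retentive coupling, retentive ipso-substitution). The side-chain E-alkene comes from SeO2 oxidation of the E-methyl group of a prenyl-type bromide.

Key step: step 11

Assumption: the Cu(OTf)2–(S,S)-t-Bu-box catalyst is taken to deliver the enol silane to the si face of the chelated α-keto ester, as it does with pyruvate esters, which corresponds to the (S) alcohol required; should the opposite sense be found, the (R,R) ligand would be used.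

**Route**

Step 1
Reactants: 1 5-bromo-2-methylpent-2-ene
Product: 2 (E)-5-bromo-2-methylpent-2-en-1-ol
Conditions: SeO2 (0.3 equiv), t-BuOOH (2.5 equiv), CH2Cl2, 0 °C → rt
Reagents that add atoms: selenium dioxide O=[Se]=O (oxygen donor, regenerated by tert-butyl hydroperoxide CC(C)(C)OO)
Why: Catalytic SeO2 allylic oxidation (ene reaction followed by [2,3]-sigmatropic shift) hydroxylates the E-methyl group of a 2-methylalk-2-ene, so the (E)-allylic alcohol should form while the primary bromide is left alone.

Step 2
Reactants: 2 (E)-5-bromo-2-methylpent-2-en-1-ol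
Product: 3 (E)-5-bromo-1-(tert-butyldiphenylsilyloxy)-2-methylpent-2-ene
Conditions: TBDPSCl, imidazole, CH2Cl2, 0 °C → rt
Reagents that add atoms: tert-butyl(chloro)diphenylsilane CC(C)(C)[Si](Cl)(c1ccccc1)c1ccccc1
Why: Routine silylation of a primary alcohol; the bulky silyl ether is chosen because it must later withstand organozinc, Grignard and SnCl4 conditions.

Step 3
Reactants: 4 4-(trimethylsilyl)but-3-yn-1-ol
Product: 6 (E)-4-iodo-4-(trimethylsilyl)but-3-en-1-ol, via alkenylalane 5 (not isolated)
Conditions: i-Bu2AlH (2.5 equiv), Et2O, 0 °C → reflux; then I2, THF, –78 → 0 °C; aq. potassium sodium tartrate, Na2S2O3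
Reagents that add atoms: iodine II
Why: Hydroalumination of a 1-silylalkyne in a donor solvent is a cis addition that puts aluminium on the silicon-bearing carbon (the first equivalent of hydride only forms the aluminium alkoxide), and iodinolysis of the alkenyl–aluminium bond with retention should leave SiMe3 cis to the carbon chain.

Step 4
Reactants: 6 (E)-4-iodo-4-(trimethylsilyl)but-3-en-1-ol
Product: 7 (E)-4-bromo-1-iodo-1-(trimethylsilyl)but-1-ene
Conditions: CBr4, PPh3, CH2Cl2, 0 °C
Reagents that add atoms: tetrabromomethane BrC(Br)(Br)Br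
Why: Appel reaction of a primary alcohol, to which the alkenyl iodide and the alkenylsilane are inert; converting the hydroxyl at this point removes the acidic proton before the organozinc coupling.

Step 5
Reactants: 3 (E)-5-bromo-1-(tert-butyldiphenylsilyloxy)-2-methylpent-2-ene; 7 (E)-4-bromo-1-iodo-1-(trimethylsilyl)but-1-ene
Product: 9 (2E,6Z)-9-bromo-1-(tert-butyldiphenylsilyloxy)-2-methyl-6-(trimethylsilyl)nona-2,6-diene, via alkylzinc bromide 8 (not isolated)
Conditions: 3, Zn dust (activated with BrCH2CH2Br, Me3SiCl), LiCl, THF, 50 °C, solution cannulated off excess Zn; then 7, PdCl2(dppf) (5 mol %), THF, rt → 40 °C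
Reagents that add atoms: none
Why: LiCl-assisted zinc insertion into the primary bromide followed by Negishi coupling at the alkenyl iodide, which should proceed with retention of geometry and leave the unactivated primary C–Br bond of 7 untouched because neither the alkylzinc nor the phosphine-ligated palladium catalyst attacks it at this temperature.

Step 6
Reactants: 9 (2E,6Z)-9-bromo-1-(tert-butyldiphenylsilyloxy)-2-methyl-6-(trimethylsilyl)nona-2,6-diene; 10 diallyl oxalate
Product: 12 allyl (5Z,9E)-11-(tert-butyldiphenylsilyloxy)-10-methyl-2-oxo-6-(trimethylsilyl)undeca-5,9-dienoate, via Grignard reagent 11 (not isolated)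
Conditions: Mg turnings, THF, rt; then added to 10 (3 equiv), THF–Et2O, –78 °C; aq. NH4Cl at –78 °C
Reagents that add atoms: none
Why: Grignard acylation with an excess of a dialkyl oxalate at low temperature stops at the α-keto ester because the magnesium hemiketalate does not collapse before the cold quench.

Step 7
Reactants: 13 2',5'-dihydroxyacetophenone
Product: 14 2',5'-bis(tert-butyldimethylsilyloxy)acetophenone
Conditions: TBSCl (2.5 equiv), imidazole, DMF, rt → 40 °C
Reagents that add atoms: tert-butyl(chloro)dimethylsilane CC(C)(C)[Si](C)(C)Cl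
Why: Silylation of both phenols, the hydrogen-bonded 2'-hydroxyl reacting more slowly and therefore needing the excess and gentle warming.

Step 8
Reactants: 14 2',5'-bis(tert-butyldimethylsilyloxy)acetophenone
Product: 15 1-[2,5-bis(tert-butyldimethylsilyloxy)phenyl]-1-(trimethylsilyloxy)ethene
Conditions: Me3SiOTf, Et3N, CH2Cl2, 0 °C
Reagents that add atoms: trimethylsilyl trifluoromethanesulfonate C[Si](C)(C)OS(=O)(=O)C(F)(F)F
Why: Soft enolisation of a methyl ketone to its enol silane, which avoids a free enolate that could take over the neighbouring aryl silyl group.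

Step 9
Reactants: 12 allyl (5Z,9E)-11-(tert-butyldiphenylsilyloxy)-10-methyl-2-oxo-6-(trimethylsilyl)undeca-5,9-dienoate; 15 1-[2,5-bis(tert-butyldimethylsilyloxy)phenyl]-1-(trimethylsilyloxy)ethene
Product: 17 allyl (2S,5Z,9E)-2-{2-[2,5-bis(tert-butyldimethylsilyloxy)phenyl]-2-oxoethyl}-11-(tert-butyldiphenylsilyloxy)-2-hydroxy-10-methyl-6-(trimethylsilyl)undeca-5,9-dienoate, via tertiary trimethylsilyl ether 16 (not isolated)
Conditions: [Cu((S,S)-t-Bu-box)](OTf)2 (10 mol %), THF, –78 °C; then 1 M HCl, THF, 0 °C
Reagents that add atoms: none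
Why: Mukaiyama aldol addition catalysed by the divalent copper bis(oxazoline) complex: the α-keto ester binds copper through both carbonyl oxygens, a tert-butyl group of the ligand covers the re face of the ketone, the enol silane adds to the si face to set C2 as (S) in silyl ether 16, and dilute acid then frees the tertiary alcohol without touching the aryl or tert-butyldiphenylsilyl ethers.

Step 10
Reactants: 17 the (S)-tertiary alcohol from step 9; 18 chloromethyl methyl ether
Product: 19 allyl (2S,5Z,9E)-2-{2-[2,5-bis(tert-butyldimethylsilyloxy)phenyl]-2-oxoethyl}-11-(tert-butyldiphenylsilyloxy)-2-(methoxymethoxy)-10-methyl-6-(trimethylsilyl)undeca-5,9-dienoate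
Conditions: 18 (excess), i-Pr2NEt, n-Bu4NI (cat.), ClCH2CH2Cl, 0 → 45 °C
Reagents that add atoms: none
Why: Methoxymethyl ether formation by alkylation of the alcohol with an α-chloro ether under amine base and iodide catalysis, which needs no alkoxide and so should not trigger retro-aldol cleavage next to the aryl ketone.

Step 11
Reactants: 19 the methoxymethyl ether (Z)-vinylsilane from step 10
Product: 20 allyl (S)-2-{2-[2,5-bis(tert-butyldimethylsilyloxy)phenyl]-2-oxoethyl}-6-[(E)-5-(tert-butyldiphenylsilyloxy)-4-methylpent-3-enyl]-2,3,4,7-tetrahydrooxepine-2-carboxylate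
Conditions: SnCl4 (2.5 equiv), 2,6-di-tert-butyl-4-methylpyridine (0.5 equiv), CH2Cl2 (0.01 M), –78 → –20 °C; aq. NaHCO3
Reagents that add atoms: none
Why: SnCl4 binds the less hindered methoxy oxygen of the acetal and expels methoxide, leaving an O1=CH2 oxocarbenium ion on the tertiary oxygen. The Z-vinylsilane attacks this cation through its silicon-bearing carbon C6, the positive charge developing at C5 β to silicon, and chloride then removes Me3Si to restore the C5=C6 double bond. The closest known reaction is the Lewis-acid-promoted cyclisation of formaldehyde acetals of (Z)-5-silylalk-4-en-1-ols to 2,3,4,7-tetrahydrooxepines, a vinylsilane-terminated Prins-type cyclisation. The oxepene closes in a 7-endo mode with both alkene carbons in the ring; no stereocenter is formed and C2 is not involved. The step needs ipso attack at C6 (seven-membered ring) in preference to attack through C5 (six-membered ring), which the β-silyl effect and the cis arrangement of silicon and C4 should provide, retention placing the side chain on C6. It also needs the cation to cyclise faster than it is caught by the ester or ketone oxygen, which excess SnCl4 bound to the carbonyl groups and high dilution should favour, while the hindered pyridine suppresses protodesilylation.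

Step 12
Reactants: 20 the fully protected oxepene from step 11
Product: 21 allyl (S)-2-[2-(2,5-dihydroxyphenyl)-2-oxoethyl]-6-[(E)-5-hydroxy-4-methylpent-3-enyl]-2,3,4,7-tetrahydrooxepine-2-carboxylate
Conditions: n-Bu4NF, AcOH (1:1, excess), THF, 0 °C → rt
Reagents that add atoms: none
Why: Fluoride desilylation of the two aryl silyl ethers and the primary silyl ether, buffered with acetic acid so that basic fluoride neither opens the β-alkoxy ketone by elimination nor attacks the allyl ester.

Step 13
Reactants: 21 the triol allyl ester from step 12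
Product: 22 (S)-2-[2-(2,5-dihydroxyphenyl)-2-oxoethyl]-6-[(E)-5-hydroxy-4-methylpent-3-enyl]-2,3,4,7-tetrahydrooxepine-2-carboxylic acid
Conditions: Pd(PPh3)4 (5 mol %), morpholine, THF, rt, argon; then aq. NaH2PO4 (pH 3)
Reagents that add atoms: none
Why: Tsuji–Trost deallylation, in which zerovalent palladium ionises the allyl ester to a π-allyl complex that morpholine intercepts, freeing the acid under nearly neutral conditions that should leave the β-alkoxy ketone, the hydroquinone and C2 unchanged.

**Compound list**

1 | 5-bromo-2-methylpent-2-ene | CC(C)=CCCBr | starting material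
2 | (E)-5-bromo-2-methylpent-2-en-1-ol | C/C(=C\CCBr)CO | intermediate
3 | (E)-5-bromo-1-(tert-butyldiphenylsilyloxy)-2-methylpent-2-ene | C/C(=C\CCBr)CO[Si](c1ccccc1)(c1ccccc1)C(C)(C)C | intermediate
4 | 4-(trimethylsilyl)but-3-yn-1-ol | C[Si](C)(C)C#CCCO | starting material
5 | diisobutylaluminium (Z)-4-(diisobutylalumino)-4-(trimethylsilyl)but-3-en-1-olate (alkenylalane) | CC(C)C[Al](CC(C)C)OCC/C=C(\[Si](C)(C)C)[Al](CC(C)C)CC(C)C | intermediate (not isolated)
6 | (E)-4-iodo-4-(trimethylsilyl)but-3-en-1-ol | C[Si](C)(C)/C(I)=C\CCO | intermediate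
7 | (E)-4-bromo-1-iodo-1-(trimethylsilyl)but-1-ene | C[Si](C)(C)/C(I)=C\CCBr | intermediate
8 | [(E)-5-(tert-butyldiphenylsilyloxy)-4-methylpent-3-enyl]zinc bromide | Br[Zn]CC/C=C(\C)CO[Si](c1ccccc1)(c1ccccc1)C(C)(C)C | intermediate (not isolated)
9 | (2E,6Z)-9-bromo-1-(tert-butyldiphenylsilyloxy)-2-methyl-6-(trimethylsilyl)nona-2,6-diene | BrCC/C=C(/CC/C=C(\C)CO[Si](c1ccccc1)(c1ccccc1)C(C)(C)C)[Si](C)(C)C | intermediate
10 | diallyl oxalate | C=CCOC(=O)C(=O)OCC=C | starting material
11 | [(3Z,7E)-9-(tert-butyldiphenylsilyloxy)-8-methyl-4-(trimethylsilyl)nona-3,7-dienyl]magnesium bromide | Br[Mg]CC/C=C(/CC/C=C(\C)CO[Si](c1ccccc1)(c1ccccc1)C(C)(C)C)[Si](C)(C)C | intermediate (not isolated)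
12 | allyl (5Z,9E)-11-(tert-butyldiphenylsilyloxy)-10-methyl-2-oxo-6-(trimethylsilyl)undeca-5,9-dienoate | C=CCOC(=O)C(=O)CC/C=C(/CC/C=C(\C)CO[Si](c1ccccc1)(c1ccccc1)C(C)(C)C)[Si](C)(C)C | intermediate
13 | 2',5'-dihydroxyacetophenone | CC(=O)c1cc(O)ccc1O | starting material
14 | 2',5'-bis(tert-butyldimethylsilyloxy)acetophenone | CC(=O)c1cc(O[Si](C)(C)C(C)(C)C)ccc1O[Si](C)(C)C(C)(C)C | intermediate
15 | 1-[2,5-bis(tert-butyldimethylsilyloxy)phenyl]-1-(trimethylsilyloxy)ethene | C=C(O[Si](C)(C)C)c1cc(O[Si](C)(C)C(C)(C)C)ccc1O[Si](C)(C)C(C)(C)C | intermediate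
16 | allyl (2S,5Z,9E)-2-{2-[2,5-bis(tert-butyldimethylsilyloxy)phenyl]-2-oxoethyl}-11-(tert-butyldiphenylsilyloxy)-10-methyl-6-(trimethylsilyl)-2-(trimethylsilyloxy)undeca-5,9-dienoate | C/C(=C\CC/C(=C/CC[C@](CC(=O)c1cc(O[Si](C)(C)C(C)(C)C)ccc1O[Si](C)(C)C(C)(C)C)(C(=O)OCC=C)O[Si](C)(C)C)[Si](C)(C)C)CO[Si](c1ccccc1)(c1ccccc1)C(C)(C)C | intermediate (not isolated)
17 | allyl (2S,5Z,9E)-2-{2-[2,5-bis(tert-butyldimethylsilyloxy)phenyl]-2-oxoethyl}-11-(tert-butyldiphenylsilyloxy)-2-hydroxy-10-methyl-6-(trimethylsilyl)undeca-5,9-dienoate | C/C(=C\CC/C(=C/CC[C@](CC(=O)c1cc(O[Si](C)(C)C(C)(C)C)ccc1O[Si](C)(C)C(C)(C)C)(C(=O)OCC=C)O)[Si](C)(C)C)CO[Si](c1ccccc1)(c1ccccc1)C(C)(C)C | intermediate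
18 | chloromethyl methyl ether | COCCl | starting material
19 | allyl (2S,5Z,9E)-2-{2-[2,5-bis(tert-butyldimethylsilyloxy)phenyl]-2-oxoethyl}-11-(tert-butyldiphenylsilyloxy)-2-(methoxymethoxy)-10-methyl-6-(trimethylsilyl)undeca-5,9-dienoate | C/C(=C\CC/C(=C/CC[C@](CC(=O)c1cc(O[Si](C)(C)C(C)(C)C)ccc1O[Si](C)(C)C(C)(C)C)(C(=O)OCC=C)OCOC)[Si](C)(C)C)CO[Si](c1ccccc1)(c1ccccc1)C(C)(C)C | intermediate
20 | allyl (S)-2-{2-[2,5-bis(tert-butyldimethylsilyloxy)phenyl]-2-oxoethyl}-6-[(E)-5-(tert-butyldiphenylsilyloxy)-4-methylpent-3-enyl]-2,3,4,7-tetrahydrooxepine-2-carboxylate | C/C(=C\CCC1=CCC[C@](CC(=O)c2cc(O[Si](C)(C)C(C)(C)C)ccc2O[Si](C)(C)C(C)(C)C)(C(=O)OCC=C)OC1)CO[Si](c1ccccc1)(c1ccccc1)C(C)(C)C | intermediate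
21 | allyl (S)-2-[2-(2,5-dihydroxyphenyl)-2-oxoethyl]-6-[(E)-5-hydroxy-4-methylpent-3-enyl]-2,3,4,7-tetrahydrooxepine-2-carboxylate | C/C(=C\CCC1=CCC[C@](CC(=O)c2cc(O)ccc2O)(C(=O)OCC=C)OC1)CO | intermediate
22 | (S)-2-[2-(2,5-dihydroxyphenyl)-2-oxoethyl]-6-[(E)-5-hydroxy-4-methylpent-3-enyl]-2,3,4,7-tetrahydrooxepine-2-carboxylic acid | C/C(=C\CCC1=CCC[C@](CC(=O)c2cc(O)ccc2O)(C(=O)O)OC1)CO | target

**Step count**

Total: 13 steps. Longest linear sequence: 9 steps (from 1 through steps 1, 2, 5, 6, 9, 10, 11, 12, 13; the same length from 4 through steps 3, 4, 5, 6, 9–13).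

**Steps most likely to fail**

1. Step 11 (ring closure). Several processes could divert it:
 - the Lewis acid may be chelated between a carbonyl oxygen and the inner acetal oxygen, so that the whole acetal is split off instead of methoxide;
 - the cation may be captured by the ester or ketone oxygen;
 - closure may occur through C5 to a six-membered ring;
 - the vinylsilane may be protodesilylated before it cyclises.

 The fallback sets out from 17 and comes back at 20. Alcohol 17 is etherified with 2-methoxyethoxymethyl chloride (i-Pr2NEt, n-Bu4NI, ClCH2CH2Cl) to give the 2-methoxyethoxymethyl ether F1. In F1 the two outer oxygens hold SnCl4 as a five-membered chelate, so only the glycol arm can leave and the same O1=CH2 cation is released in the required sense at lower temperature. Ring closure onto C6 with loss of Me3Si then gives 20. This changes the cation precursor and the way it is ionised, and it is the acetal type for which this cyclisation to oxepenes is best established.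

2. Step 10 (etherification of the tertiary alcohol). The hindered, electron-poor hydroxyl may be alkylated so slowly that prolonged heating with amine leads to retro-aldol fragmentation or elimination. The fallback sets out from 17 and comes back at 19. The methoxymethyl group is transferred from methoxymethyl 2-pyridyl sulfide with AgOTf and NaOAc in THF at rt. Thiophilic activation of the sulfide delivers the alkylating cation under buffered, base-free conditions without heating. No new compound arises on the way (F0).

3. Step 9 (aldol). Facial selectivity may be poor or turnover slow, because the enol silane is bulky and twisted by its ortho substituent and the keto ester carries a longer chain than pyruvate. The fallback sets out from 12 and 15 and comes back at 17. The addition is run with Cu(OTf)2 and the achiral ligand 2,2'-isopropylidenebis(4,4-dimethyl-2-oxazoline) to give the racemic trimethylsilyl ether F2. This is hydrolysed with 1 M HCl to the racemic tertiary alcohol F3, and the enantiomers are separated by preparative chromatography on a chiral stationary phase, the (S) enantiomer being 17. Asymmetric induction is thus replaced by resolution at the first stage that carries the stereocenter.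

**Further compounds**

F1 | step 11 | allyl (2S,5Z,9E)-2-{2-[2,5-bis(tert-butyldimethylsilyloxy)phenyl]-2-oxoethyl}-11-(tert-butyldiphenylsilyloxy)-2-[(2-methoxyethoxy)methoxy]-10-methyl-6-(trimethylsilyl)undeca-5,9-dienoate | C/C(=C\CC/C(=C/CC[C@](CC(=O)c1cc(O[Si](C)(C)C(C)(C)C)ccc1O[Si](C)(C)C(C)(C)C)(C(=O)OCC=C)OCOCCOC)[Si](C)(C)C)CO[Si](c1ccccc1)(c1ccccc1)C(C)(C)C
F0 | step 10 | none | none
F2 | step 9 | racemic allyl (5Z,9E)-2-{2-[2,5-bis(tert-butyldimethylsilyloxy)phenyl]-2-oxoethyl}-11-(tert-butyldiphenylsilyloxy)-10-methyl-6-(trimethylsilyl)-2-(trimethylsilyloxy)undeca-5,9-dienoate | C/C(=C\CC/C(=C/CCC(CC(=O)c1cc(O[Si](C)(C)C(C)(C)C)ccc1O[Si](C)(C)C(C)(C)C)(C(=O)OCC=C)O[Si](C)(C)C)[Si](C)(C)C)CO[Si](c1ccccc1)(c1ccccc1)C(C)(C)C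
F3 | step 9 | racemic allyl (5Z,9E)-2-{2-[2,5-bis(tert-butyldimethylsilyloxy)phenyl]-2-oxoethyl}-11-(tert-butyldiphenylsilyloxy)-2-hydroxy-10-methyl-6-(trimethylsilyl)undeca-5,9-dienoate | C/C(=C\CC/C(=C/CCC(CC(=O)c1cc(O[Si](C)(C)C(C)(C)C)ccc1O[Si](C)(C)C(C)(C)C)(C(=O)OCC=C)O)[Si](C)(C)C)CO[Si](c1ccccc1)(c1ccccc1)C(C)(C)C
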